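# Total synthesis proposal for CNP0305796.2 (32): Claisen ring expansion of a 2-methylidene-tetrahydrofuran to the hydroazulenone

## The problem

The target 32 is a trans-fused bicyclo[5.3.0]decane of the daucane type: a cyclopentane (C1–C5) shares the C1–C5 bond with a cycloheptene (C5–C10 and C1). The numbering used throughout is C1 (ring-fusion carbon with methyl), C2, C3, C4 (hydroxyl and isopropyl), C5 (ring-fusion hydrogen), C6 (4-hydroxybenzoyloxy), C7=C8 (methyl on C8), C9 (acetoxy) and C10. Five stereocentres, (1R,4R,5S,6S,9S), have to be set: H5 and the oxygens on C6 and C9 lie on one face, the C1 methyl and the C4 hydroxyl on the other. C1 is quaternary and cannot be repaired later, so it must be set early with absolute control. Once in place, the angular methyl is the natural control element for C5 and C6 (addition to a C5=C6 bond) and for C4 (addition to a C4 ketone), whereas C9, on the far side of the seven-membered ring, calls for reagent control. The C6–C7=C8–C9 unit is a doubly allylic 1,4-diester that will not tolerate strong acid, strong base or zerovalent palladium (ionisation, allylic transposition, elimination, acyl migration); two different acyl groups must be placed unambiguously, and the phenol must be freed last beside an acetate. Ketone stages at C4 carry a β-oxygen at C6 and an epimerisable C5, so they invite elimination and loss of the ring fusion. The feature that opens the way is the 1,4-relation of the oxygens on C6 and C9 together with the position of C9 β to quaternary C1: if C6 and C9 share one oxygen, which C7 and C8 allow by closing a tetrahydrofuran, then C10=C9–O–C6–C5=C1 is an allyl vinyl ether whose [3,3] shift makes the C1–C10 bond, the seven-membered ring, a C9 carbonyl and a C5=C6 alkene in one step.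

## Retrosynthesis

**32 to 27 and 30.** The aryl O–Si bond and the C6 O–acyl bond are cut. The aroyl ester is introduced last because it would not survive enolate chemistry or an organometallic addition, and because a β-acyloxy ketone at the C4 ketone stage would eliminate. Acid 30 comes in one step from 4-hydroxybenzoic acid 28; its silyl ether can be cleaved by fluoride without touching either ester. The forward reaction has to acylate a hindered secondary alcohol beside an inert tertiary one.

**27 to 26 to 25.** The C9 O–acetyl bond and the C6 O–Si bond are cut. Acetylating C9 while C6 is still silylated removes any question of which secondary hydroxyl reacts; the reverse order would rely on selectivity between two allylic alcohols. Triol derivative 25 carries all five stereocentres and only one protecting group.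

**25 to 24 to 23.** The C4–isopropyl bond is cut, leading back to C4 ketone 24 and its ethylene ketal 23. Carrying the tertiary carbinol through the whole route would add a second, uncontrolled stereocentre before the key step, whereas a ketal is achiral and inert. The forward addition must be non-basic (C5 is enolisable and C6 bears a leaving group) and must come from the face opposite the angular methyl.

**23 to 22 to 20 to 18.** The C9–H bond, the C7=C8 double bond and the C8–CH3 bond are cut in turn. The α-methyl cycloheptenone 22 is the most direct source of the C9 allylic alcohol and is a good substrate for catalyst-controlled reduction. It arises from ketone 18 by methylation to 20 and dehydrogenation. Because C1 is quaternary, dehydrogenation of the C9 ketone can run only towards C7, so no regiochemical question arises there.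

**18 to 16 to 14 to 13.** The C6–O and C5–H bonds are cut back to the C5=C6 alkene of 13. Syn-hydroboration installs both in one operation with the cis relation the target needs, and boron goes to the less substituted C6. Borane would reduce the C9 ketone, so it is masked as the dimethyl ketal 14, which can later be hydrolysed selectively in the presence of the more robust C4 dioxolane.

**13 to 12 (key disconnection).** The C1–C10 bond is cut and the C6–O bond re-formed, which turns the carbocycle into the 2-methylidene-5-(cyclopentenyl)oxolane 12. This cut is preferred to cutting C8–C9 or C5–C6 because it creates the quaternary centre and the seven-membered ring together and relays one easily made carbinol centre (C6) to C1. The precursor has one stereocentre and no carbocyclic seven-membered ring. The forward reaction must tolerate a fully substituted alkene terminus.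

**12 to 11 to 9.** The exocyclic methylene is cut back to the carbonyl of lactone 11, and the C6–H bond back to keto ester 9. Asymmetric ketone reduction is the simplest way to an enantiopure secondary allylic alcohol on a tetrasubstituted alkene; the γ-hydroxy ester closes to the lactone by itself.

**9 to 5 and 6; 5 to 3 to 1 and 4.** The C5–C6 bond is cut between a vinyl anion equivalent from bromo ketal 5 and succinic anhydride 6, which supplies C6–C9. Bromo ketal 5 comes from 3-methylcyclopent-2-en-1-one 1 by α-bromination to bromo enone 3 and ketalisation with ethylene glycol 4. All four building blocks 1, 4, 6 and 28 are commercial.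

## Roads not taken

**Alternative 1:** The C1–C5 bond of the five-membered ring is cut. Commercial (S)-citronellol A1 would supply C1 with its methyl group, and degradation of A1 at its alkene end would lead to the α-diazo-β-keto ester A2. Rh2(OAc)4 (divalent rhodium) would decompose the diazo group of A2, and insertion of the carbene carbon C5 into the tertiary C1–H bond with retention would close cyclopentanone A3 with the quaternary methyl centre.
- Merits: C1 comes from the chiral pool in A1, and tertiary C–H insertion with retention is dependable. A3 already has the C4 carbonyl for the isopropyl addition.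
- Weak points: only the small ring is made. The seven-membered ring, with C6, C9, the C7=C8 bond and the C8 methyl, must then be annulated from the C5 ester and the C10–C9 silyloxyethyl arm in a second, longer ring-forming campaign. C5 in A3 is an epimerisable β-keto ester carbon, so it carries no lasting stereochemical information.
- Comparison: on the security of C1 this road is better than the chosen plan, whose Claisen shift onto a fully substituted terminus is untested. The chosen plan sets against it that a single step forms the quaternary centre and the seven-membered ring and leaves a carbonyl at C9 and an alkene at C5=C6, exactly where the remaining groups are needed.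

**Alternative 2:** The C1–C5 and C7–C8 bonds are cut. Catalytic Et3SiOSO2CF3 would open the epoxide of the epoxy enol silane A4 at C5, and the tethered diene would capture the allyl cation terminus C5–C6–C7 so formed in an intramolecular (4+3) cycloaddition. The product is bicyclic ketone A5 with both rings, C1, C5, the C4 silyl ether with its isopropyl group, and a C6 carbonyl.
- Merits: this is the most convergent road to the bicycle. It settles C4 before the rings exist, which the chosen plan leaves as a late risk.
- Weak points: A5 has its alkene at C9=C10 and a methyl-bearing stereocentre at C8, while the target needs C7=C8 and oxygen at C9. An oxidative allylic transposition in a ring with few handles would be required, and the C8 centre set in the cycloaddition is destroyed afterwards. The C6 ketone must be reduced next to an epimerisable C5. Facial and endo/exo selectivity with a fully substituted diene terminus rests on the C4 centre alone. The enantiopure trisubstituted epoxide of A4 needs its own asymmetric step.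
- Comparison: in step economy to the core, alternative 2 is better. The chosen plan offers a key-step product whose functional groups (C9=O, C5=C6, masked C4=O) each sit on the carbon where the target needs them, so no transposition is required.

**Alternative 3:** The C1–C10 and C5–C6 bonds are cut. Cu(OTf)2 with a chiral N-heterocyclic carbene ligand would catalyse conjugate addition of the vinyl Grignard reagent A6, (E)-2-(trimethylsilyl)ethenylmagnesium bromide, to C1 of enone 1. Aldol trapping at C5 in the same flask by the iodo-enal A7, (Z)-3-iodobut-2-enal, would give aldol A8 with C1, C5 and C6 set.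
- Merits: it starts from the same commercial enone and reaches three stereocentres in the first step. The vinyl iodide from A7 already holds C7=C8 with its methyl, and the vinylsilane from A6 is a latent C10–C9 aldehyde, so closing C8–C9 would give the C9 carbinol directly. This is probably the shortest route and is better than the chosen plan for the C6–C9 segment.
- Weak points: β-methylcyclopentenones are among the least reactive and least selective acceptors for quaternary-centre-forming conjugate additions, and an insufficient enantiomeric excess cannot be upgraded by a later transfer step. The configuration at C6 depends on an intermolecular aldol of a hindered, fully substituted enolate. A8 is a β-hydroxy cyclopentanone with a free C4 ketone, prone to retro-aldol cleavage, dehydration and C5 epimerisation in every later step. The seven-membered ring closure sets C9 under substrate control only.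
- Comparison: the chosen plan sets against it two dependable oxazaborolidine reductions for absolute control, chirality transfer to C1 through a constrained transition state, a C4 carbonyl that stays masked until it is used, and C5/C6 set together by a syn addition.

Key step: step 6

## Route

Assumption: the target is read from its SMILES as the (1R,4R,5S,6S,9S) isomer in the numbering given under "The problem" (trans ring fusion; O6, O9 and H5 cis to one another and trans to the C1 methyl and the C4 hydroxyl), and all locants and descriptors of the bicyclic compounds follow that numbering.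

Step 1
Reactants: 1 3-methylcyclopent-2-en-1-one
Product: 3 2-bromo-3-methylcyclopent-2-en-1-one, via 2,3-dibromo-3-methylcyclopentan-1-one 2 (not isolated)
Conditions: Br2, CH2Cl2, 0 °C; then Et3N, 0 °C to rt
Reagents that add atoms: bromine, BrBr
Why: Bromine adds across the enone double bond and triethylamine removes HBr from the dibromide (addition–elimination α-bromination of an enone), which returns the conjugated alkene with bromine on C2.

Step 2
Reactants: 3 2-bromo-3-methylcyclopent-2-en-1-one, 4 ethylene glycol
Product: 5 6-bromo-7-methyl-1,4-dioxaspiro[4.4]non-6-ene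
Conditions: p-toluenesulfonic acid monohydrate (cat.), benzene, reflux, Dean–Stark trap
Reagents that add atoms: none
Why: Acid-catalysed ketalisation with azeotropic removal of water; as with the parent 2-bromocyclopentenone the bromine-bearing tetrasubstituted alkene stays in place, and the ketal turns the enone into a substrate for halogen–metal exchange.

Step 3
Reactants: 5 6-bromo-7-methyl-1,4-dioxaspiro[4.4]non-6-ene, 6 succinic anhydride
Product: 9 methyl 4-(7-methyl-1,4-dioxaspiro[4.4]non-6-en-6-yl)-4-oxobutanoate, via vinyllithium 7 (not isolated), via lithium keto carboxylate 8 (not isolated)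
Conditions: n-BuLi, THF, −78 °C; cannulated into 6 (2 equiv), THF, −78 to 0 °C; then MeI, DMF, rt
Reagents that add atoms: iodomethane, CI
Why: Bromine–lithium exchange gives the vinyllithium, which opens the anhydride to a keto carboxylate; inverse addition to excess anhydride limits a second addition to the new ketone, and O-alkylation of the carboxylate in the same flask gives the methyl ester.

Step 4
Reactants: 9 methyl 4-(7-methyl-1,4-dioxaspiro[4.4]non-6-en-6-yl)-4-oxobutanoate
Product: 11 (5S)-5-(7-methyl-1,4-dioxaspiro[4.4]non-6-en-6-yl)oxolan-2-one, via hydroxy ester 10 (not isolated)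
Conditions: (R)-1-methyl-3,3-diphenyltetrahydro-1H,3H-pyrrolo[1,2-c][1,3,2]oxazaborole (20 mol%), BH3·SMe2, THF, −20 °C; MeOH; then 1,8-diazabicyclo[5.4.0]undec-7-ene (cat.), PhMe, 40 °C
Reagents that add atoms: none
Why: Corey–Bakshi–Shibata reduction: the ketone binds with the bulky tetrasubstituted cyclopentenyl group as the large substituent and the CH2 chain as the small one, so the (R)-catalyst should deliver hydride to give the 4S alcohol; the γ-hydroxy ester then lactonises under mild base, which avoids acid that could ionise the allylic C–O bond.

Step 5
Reactants: 11 (5S)-5-(7-methyl-1,4-dioxaspiro[4.4]non-6-en-6-yl)oxolan-2-one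
Product: 12 (2S)-5-methylidene-2-(7-methyl-1,4-dioxaspiro[4.4]non-6-en-6-yl)oxolane
Conditions: Cp2TiMe2 (2.5 equiv), PhMe, 70 °C, dark; then pentane, filtration through basic Al2O3
Reagents that add atoms: dimethyltitanocene Cp2TiMe2, C[Ti](C)(C1C=CC=C1)C1C=CC=C1
Why: Petasis methylenation of a lactone: thermally generated Cp2Ti=CH2 adds to the carbonyl and cycloreverts to the exocyclic enol ether; the medium is non-acidic, so the enol ether does not migrate into the ring and the carbinol centre is untouched.

Step 6
Reactants: 12 (2S)-5-methylidene-2-(7-methyl-1,4-dioxaspiro[4.4]non-6-en-6-yl)oxolane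
Product: 13 (1R)-hydroazulenone [C9 ketone; C5=C6 alkene; C4 ethylene ketal; C1 methyl]
Conditions: degassed PhMe (0.02 M), Et3N (10 mol%), base-washed sealed tube, 190 °C
Reagents that add atoms: none
Why: Thermal [3,3] sigmatropic (Claisen) rearrangement of the allyl vinyl ether C10=C9–O–C6–C5=C1: C10 bonds to C1 as the C6–O bond breaks, so the enol ether becomes the C9 ketone and the alkene moves to C5=C6. The closest known reaction is the ring-expanding Claisen rearrangement of 2-methylidene-5-vinyltetrahydrofurans to cyclohept-4-enones; here the vinyl terminus is fully substituted, which is why a high temperature is planned. The seven-membered carbocycle closes by C–C bond formation between the exocyclic methylene carbon and the distal alkene carbon through a boat-like, bridged transition state in which the ring oxygen is the one-atom bridge that is given up; the five-membered carbocycle is already present. The new stereocentre C1 is controlled by the C6 carbinol centre: the shift is suprafacial on the allyl unit and the tether allows only the geometry that gives a cis ring alkene (C7 and C1 on the same side of C5=C6), so the 6S ether can give only the 1R ketone. The step needs the [3,3] path to win over ionisation, a [1,3] shift and acid-catalysed migration of the exocyclic enol ether into the ring; a non-polar medium, base-washed glass and a trace of amine secure this. The C1 methyl has to pass over the tetrahydrofuran ring in the transition state, which raises the barrier but cannot change the stereochemical outcome.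

Step 7
Reactants: 13 (1R)-hydroazulenone [C9 ketone; C5=C6 alkene; C4 ethylene ketal; C1 methyl]
Product: 14 (1R)-bis-ketal [C9 dimethyl ketal; C4 ethylene ketal; C5=C6 alkene]
Conditions: MeOSiMe3 (3 equiv), Me3SiOTf (2 mol%), CH2Cl2, −78 °C; pyridine quench
Reagents that add atoms: methoxytrimethylsilane, CO[Si](C)(C)C
Why: Silyl-triflate-catalysed aprotic ketalisation with an alkoxysilane, driven by formation of hexamethyldisiloxane; at −78 °C without protic acid the allylic dioxolane should neither exchange (any opened oxocarbenium recloses intramolecularly) nor lose the position of its double bond, and the acyclic ketal masks C9 against borane.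

Step 8
Reactants: 14 (1R)-bis-ketal [C9 dimethyl ketal; C4 ethylene ketal; C5=C6 alkene]
Product: 16 (1R,5S,6S)-alcohol [C6 hydroxyl; trans ring fusion; C9 dimethyl ketal; C4 ethylene ketal], via alkylborane 15 (not isolated)
Conditions: BH3·THF (3 equiv), THF, 0 °C to rt; then NaOH (3 M), H2O2 (30%), 0 °C to rt
Reagents that add atoms: hydrogen peroxide, OO
Why: Hydroboration–oxidation: borane adds syn across C5=C6 with boron on the less substituted C6, and approach from the face opposite the angular C1 methyl should place H5 and boron on that face; oxidation with retention then gives the 6S alcohol with the trans ring fusion (5S).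

Step 9
Reactants: 16 (1R,5S,6S)-alcohol [C6 hydroxyl; trans ring fusion; C9 dimethyl ketal; C4 ethylene ketal]
Product: 18 (1R,5S,6S)-ketone [C9 ketone; C6 OSiMe2tBu; C4 ethylene ketal], via silylated dimethyl ketal 17 (not isolated)
Conditions: tBuMe2SiOTf, 2,6-lutidine, CH2Cl2, −78 to 0 °C; then pyridinium p-toluenesulfonate (cat.), acetone/H2O, rt
Reagents that add atoms: tert-butyldimethylsilyl trifluoromethanesulfonate, CC(C)(C)[Si](C)(C)OS(=O)(=O)C(F)(F)F; water, O
Why: The silyl triflate silylates the hindered secondary alcohol, and mild aqueous acid then hydrolyses the acyclic dimethyl ketal far faster than the hindered, β-oxygenated dioxolane (selective ketal hydrolysis); any methyl enol ether formed from the dimethyl ketal by the triflate converges on the same ketone.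

Step 10
Reactants: 18 (1R,5S,6S)-ketone [C9 ketone; C6 OSiMe2tBu; C4 ethylene ketal]
Product: 20 C8-methyl ketone [C9 ketone; C8 methyl as epimer mixture; C6 OSiMe2tBu; C4 ethylene ketal], via lithium enolate 19 (not isolated)
Conditions: LiN(iPr)2, THF, −78 °C; MeI, −78 to −30 °C
Reagents that add atoms: iodomethane, CI
Why: Kinetic enolate alkylation: deprotonation should occur at C8 and not at C10, whose hydrogens are shielded by the adjacent quaternary C1; the configuration at C8 is irrelevant because the centre becomes trigonal in step 11.

Step 11
Reactants: 20 C8-methyl ketone [C9 ketone; C8 methyl as epimer mixture; C6 OSiMe2tBu; C4 ethylene ketal]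
Product: 22 (1R,5S,6S)-enone [C9 ketone; C7=C8 alkene; C8 methyl; C6 OSiMe2tBu; C4 ethylene ketal], via trimethylsilyl enol ether 21 (not isolated)
Conditions: Me3SiCl, Et3N, DMF, 80 °C; then Pd(OAc)2 (1.1 equiv), MeCN, rt
Reagents that add atoms: none
Why: Saegusa–Ito oxidation: equilibrating silylation favours the tetrasubstituted C8=C9 enol ether, Pd(OAc)2 (divalent palladium) forms the palladium enolate, and β-hydride elimination towards C7 gives the ring enone; the regioisomeric C9=C10 enol ether cannot eliminate because C1 is quaternary and simply returns the ketone.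

Step 12
Reactants: 22 (1R,5S,6S)-enone [C9 ketone; C7=C8 alkene; C8 methyl; C6 OSiMe2tBu; C4 ethylene ketal]
Product: 23 (1R,5S,6S,9S)-allylic alcohol [C9 hydroxyl; C7=C8 alkene; C6 OSiMe2tBu; C4 ethylene ketal]
Conditions: (R)-1-methyl-3,3-diphenyltetrahydro-1H,3H-pyrrolo[1,2-c][1,3,2]oxazaborole (0.5 equiv), BH3·SMe2, THF, −30 °C; MeOH
Reagents that add atoms: none
Why: Corey–Bakshi–Shibata reduction of an α-substituted cyclic enone: the methyl-bearing alkenyl arm (C8) acts as the large group and C10 as the small one, so the (R)-catalyst should give the 9S alcohol by 1,2-reduction under reagent control, independent of the remote ring stereocentres.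

Step 13
Reactants: 23 (1R,5S,6S,9S)-allylic alcohol [C9 hydroxyl; C7=C8 alkene; C6 OSiMe2tBu; C4 ethylene ketal]
Product: 24 (1R,5S,6S,9S)-hydroxy ketone [C4 ketone; C9 hydroxyl; C6 OSiMe2tBu]
Conditions: pyridinium p-toluenesulfonate (0.3 equiv), acetone/H2O (10:1), 50 °C
Reagents that add atoms: water, O
Why: Acid-catalysed ketal hydrolysis under conditions too weakly acidic to ionise the secondary allylic C–O bonds or to cleave the hindered silyl ether; C5 keeps its configuration as long as no base is present.

Step 14
Reactants: 24 (1R,5S,6S,9S)-hydroxy ketone [C4 ketone; C9 hydroxyl; C6 OSiMe2tBu]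
Product: 25 (1R,4R,5S,6S,9S)-6-O-(tert-butyldimethylsilyl)dauc-7-ene-4,6,9-triol
Conditions: iPrMgCl (4 equiv), CeCl3 (anhydrous, 4.5 equiv), THF, −78 to 0 °C
Reagents that add atoms: isopropylmagnesium chloride, CC(C)[Mg]Cl
Why: Organocerium 1,2-addition: the weakly basic cerium reagent should add without enolising C5, without β-elimination of the C6 silyloxy group and without β-hydride reduction; attack from the face opposite the angular C1 methyl (the face of H5) places the isopropyl group cis to H5 and the new hydroxyl cis to the methyl (4R).

Step 15
Reactants: 25 (1R,4R,5S,6S,9S)-6-O-(tert-butyldimethylsilyl)dauc-7-ene-4,6,9-triol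
Product: 26 (1R,4R,5S,6S,9S)-6-O-(tert-butyldimethylsilyl)dauc-7-ene-4,6,9-triol 9-acetate
Conditions: Ac2O, pyridine, 4-(dimethylamino)pyridine (cat.), CH2Cl2, 0 °C to rt
Reagents that add atoms: acetic anhydride, CC(=O)OC(C)=O
Why: Nucleophile-catalysed acylation of the only free secondary alcohol; the tertiary C4 hydroxyl is too hindered to react and C6 is silylated.

Step 16
Reactants: 26 (1R,4R,5S,6S,9S)-6-O-(tert-butyldimethylsilyl)dauc-7-ene-4,6,9-triol 9-acetate
Product: 27 (1R,4R,5S,6S,9S)-dauc-7-ene-4,6,9-triol 9-acetate
Conditions: HF·pyridine, pyridine, THF, 0 °C to rt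
Reagents that add atoms: none
Why: Fluoride-driven cleavage of the silyl ether in a buffered, non-basic medium, so that no alkoxide is formed that could trigger acetyl migration or elimination of the allylic acetate.

Step 17
Reactants: 28 4-hydroxybenzoic acid
Product: 30 4-[(tert-butyldimethylsilyl)oxy]benzoic acid, via bis-silyl derivative 29 (not isolated)
Conditions: tBuMe2SiCl (2.3 equiv), imidazole, DMF, rt; then AcOH, THF/H2O, rt
Reagents that add atoms: tert-butyldimethylsilyl chloride, CC(C)(C)[Si](C)(C)Cl
Why: Exhaustive silylation followed by selective hydrolysis of the silyl ester, which is far more labile than the aryl silyl ether.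

Step 18
Reactants: 27 (1R,4R,5S,6S,9S)-dauc-7-ene-4,6,9-triol 9-acetate, 30 4-[(tert-butyldimethylsilyl)oxy]benzoic acid
Product: 31 (1R,4R,5S,6S,9S)-9-acetoxy-4-hydroxydauc-7-en-6-yl 4-[(tert-butyldimethylsilyl)oxy]benzoate
Conditions: N-(3-dimethylaminopropyl)-N′-ethylcarbodiimide hydrochloride, 4-(dimethylamino)pyridine, CH2Cl2, rt to 40 °C
Reagents that add atoms: none
Why: Steglich esterification: the acylpyridinium species acylates the secondary C6 hydroxyl while the tertiary C4 hydroxyl stays free; the neutral conditions leave the allylic acetate in place.

Step 19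
Reactants: 31 (1R,4R,5S,6S,9S)-9-acetoxy-4-hydroxydauc-7-en-6-yl 4-[(tert-butyldimethylsilyl)oxy]benzoate
Product: 32 (1R,4R,5S,6S,9S)-9-acetoxy-4-hydroxydauc-7-en-6-yl 4-hydroxybenzoate (CNP0305796.2)
Conditions: HF·pyridine, pyridine, THF, 0 °C to rt
Reagents that add atoms: none
Why: The silyl ether of a phenol that carries a para acyl group is a good leaving group at silicon and is cleaved by fluoride under mild, non-basic conditions, which releases the phenol without touching the acetate, the benzoate or the allylic system.

## Compound list

1 | 3-methylcyclopent-2-en-1-one | CC1=CC(=O)CC1 | starting material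
2 | trans-2,3-dibromo-3-methylcyclopentan-1-one (racemic; one enantiomer drawn) | O=C1CC[C@](C)(Br)[C@H]1Br | intermediate
3 | 2-bromo-3-methylcyclopent-2-en-1-one | CC1=C(Br)C(=O)CC1 | intermediate
4 | ethylene glycol | OCCO | starting material
5 | 6-bromo-7-methyl-1,4-dioxaspiro[4.4]non-6-ene | CC1=C(Br)C2(CC1)OCCO2 | intermediate
6 | succinic anhydride | O=C1CCC(=O)O1 | starting material
7 | (7-methyl-1,4-dioxaspiro[4.4]non-6-en-6-yl)lithium | [Li]C1=C(C)CCC12OCCO2 | intermediate
8 | lithium 4-(7-methyl-1,4-dioxaspiro[4.4]non-6-en-6-yl)-4-oxobutanoate | [Li+].[O-]C(=O)CCC(=O)C1=C(C)CCC12OCCO2 | intermediate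
9 | methyl 4-(7-methyl-1,4-dioxaspiro[4.4]non-6-en-6-yl)-4-oxobutanoate | COC(=O)CCC(=O)C1=C(C)CCC12OCCO2 | intermediate
10 | methyl (4S)-4-hydroxy-4-(7-methyl-1,4-dioxaspiro[4.4]non-6-en-6-yl)butanoate | COC(=O)CC[C@H](O)C1=C(C)CCC12OCCO2 | intermediate
11 | (5S)-5-(7-methyl-1,4-dioxaspiro[4.4]non-6-en-6-yl)oxolan-2-one | O=C1CC[C@H](O1)C2=C(C)CCC23OCCO3 | intermediate
12 | (2S)-5-methylidene-2-(7-methyl-1,4-dioxaspiro[4.4]non-6-en-6-yl)oxolane (Claisen precursor; C6 is S) | C=C1CC[C@H](O1)C2=C(C)CCC23OCCO3 | intermediate
13 | (1R)-hydroazulenone: C9 ketone, C5=C6 alkene, C4 ethylene ketal, C1 methyl | O=C1C[C@@]2(C)CCC3(OCCO3)C2=CCC1 | intermediate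
14 | (1R)-bis-ketal: C9 dimethyl ketal, C4 ethylene ketal, C5=C6 alkene | COC1(OC)C[C@@]2(C)CCC3(OCCO3)C2=CCC1 | intermediate
15 | C6 alkylborane from 14 (boron and H5 cis, both trans to the C1 methyl) | COC1(OC)C[C@@]2(C)CCC3(OCCO3)[C@@H]2[C@@H](B)CC1 | intermediate
16 | (1R,5S,6S)-alcohol: C6 hydroxyl, trans ring fusion, C9 dimethyl ketal, C4 ethylene ketal | COC1(OC)C[C@@]2(C)CCC3(OCCO3)[C@@H]2[C@@H](O)CC1 | intermediate
17 | (1R,5S,6S)-C6 tert-butyldimethylsilyl ether of 16 | COC1(OC)C[C@@]2(C)CCC3(OCCO3)[C@@H]2[C@@H](O[Si](C)(C)C(C)(C)C)CC1 | intermediate
18 | (1R,5S,6S)-ketone: C9 ketone, C6 tert-butyldimethylsilyl ether, C4 ethylene ketal | O=C1C[C@@]2(C)CCC3(OCCO3)[C@@H]2[C@@H](O[Si](C)(C)C(C)(C)C)CC1 | intermediate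
19 | lithium C8=C9 enolate of 18 | [Li]OC=1C[C@@]2(C)CCC3(OCCO3)[C@@H]2[C@@H](O[Si](C)(C)C(C)(C)C)CC=1 | intermediate
20 | (1R,5S,6S)-C8-methyl ketone, mixture of C8 epimers | O=C1C[C@@]2(C)CCC3(OCCO3)[C@@H]2[C@@H](O[Si](C)(C)C(C)(C)C)CC1C | intermediate
21 | trimethylsilyl C8=C9 enol ether of 20 | C[Si](C)(C)OC=1C[C@@]2(C)CCC3(OCCO3)[C@@H]2[C@@H](O[Si](C)(C)C(C)(C)C)CC=1C | intermediate
22 | (1R,5S,6S)-enone: C9 ketone, C7=C8 alkene, C8 methyl, C6 silyl ether, C4 ethylene ketal | O=C1C[C@@]2(C)CCC3(OCCO3)[C@@H]2[C@@H](O[Si](C)(C)C(C)(C)C)C=C1C | intermediate
23 | (1R,5S,6S,9S)-allylic alcohol: C9 hydroxyl, C7=C8 alkene, C6 silyl ether, C4 ethylene ketal | O[C@H]1C[C@@]2(C)CCC3(OCCO3)[C@@H]2[C@@H](O[Si](C)(C)C(C)(C)C)C=C1C | intermediate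
24 | (1R,5S,6S,9S)-hydroxy ketone: C4 ketone, C9 hydroxyl, C6 silyl ether | O[C@H]1C[C@@]2(C)CCC(=O)[C@@H]2[C@@H](O[Si](C)(C)C(C)(C)C)C=C1C | intermediate
25 | (1R,4R,5S,6S,9S)-6-O-(tert-butyldimethylsilyl)dauc-7-ene-4,6,9-triol | O[C@H]1C[C@@]2(C)CC[C@@](O)(C(C)C)[C@@H]2[C@@H](O[Si](C)(C)C(C)(C)C)C=C1C | intermediate
26 | (1R,4R,5S,6S,9S)-6-O-(tert-butyldimethylsilyl)dauc-7-ene-4,6,9-triol 9-acetate | CC(=O)O[C@H]1C[C@@]2(C)CC[C@@](O)(C(C)C)[C@@H]2[C@@H](O[Si](C)(C)C(C)(C)C)C=C1C | intermediate
27 | (1R,4R,5S,6S,9S)-dauc-7-ene-4,6,9-triol 9-acetate | CC(=O)O[C@H]1C[C@@]2(C)CC[C@@](O)(C(C)C)[C@@H]2[C@@H](O)C=C1C | intermediate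
28 | 4-hydroxybenzoic acid | OC(=O)c1ccc(O)cc1 | starting material
29 | tert-butyldimethylsilyl 4-[(tert-butyldimethylsilyl)oxy]benzoate | CC(C)(C)[Si](C)(C)OC(=O)c1ccc(O[Si](C)(C)C(C)(C)C)cc1 | intermediate
30 | 4-[(tert-butyldimethylsilyl)oxy]benzoic acid | OC(=O)c1ccc(O[Si](C)(C)C(C)(C)C)cc1 | intermediate
31 | (1R,4R,5S,6S,9S)-9-acetoxy-4-hydroxydauc-7-en-6-yl 4-[(tert-butyldimethylsilyl)oxy]benzoate | CC(=O)O[C@H]1C[C@@]2(C)CC[C@@](O)(C(C)C)[C@@H]2[C@@H](OC(=O)c2ccc(O[Si](C)(C)C(C)(C)C)cc2)C=C1C | intermediate
32 | (1R,4R,5S,6S,9S)-9-acetoxy-4-hydroxydauc-7-en-6-yl 4-hydroxybenzoate (CNP0305796.2) | CC(=O)O[C@H]1C[C@@]2(C)CC[C@@](O)(C(C)C)[C@@H]2[C@@H](OC(=O)c2ccc(O)cc2)C=C1C | target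

## Step count and least certain steps

Total step count: 19. Longest linear sequence: 18 steps (steps 1–16, 18 and 19); step 17 is a one-step side branch that prepares acid 30.

**Step 6 (key step).** The rearrangement may stall because the fully substituted alkene terminus, carrying the C1 methyl, must approach the methylene carbon across the tetrahydrofuran ring. At the temperature then needed, migration of the exocyclic enol ether into the ring or ionisation of the allylic C–O bond may overtake the [3,3] shift.

Fallback, from 5 back to 13: the quaternary centre is made by an open-chain Claisen rearrangement and the ring is closed afterwards. The lithium reagent 7 made from 5 is acylated with N-methoxy-N-methylacetamide to give 1-(7-methyl-1,4-dioxaspiro[4.4]non-6-en-6-yl)ethan-1-one F1. Reduction with (S)-1-methyl-3,3-diphenyltetrahydro-1H,3H-pyrrolo[1,2-c][1,3,2]oxazaborole and BH3·SMe2 gives the (1R)-allylic alcohol F2, which is acetylated to the acetate F3. The S catalyst is needed here because the carbinol methyl takes the outer, equatorial position of a chair, whereas in 12 the ring forces the carbon substituent inside. Ireland–Claisen rearrangement (LiN(iPr)2, Me3SiCl, THF, −78 °C to reflux, then water) forms the C1–C10 bond and gives the ethylidene acid F4 with C1 in the R configuration. The acid is converted into its N-methoxy-N-methylamide F5, and but-3-enylmagnesium bromide gives the hexenone F6. Ring-closing metathesis with the second-generation Grubbs catalyst RuCl2(=CHPh)(H2IMes)(PCy3) in PhMe at 80 °C joins the internal carbon of the terminal alkene, which becomes C6, to the ring carbon C5 that carries the ethylidene group, expels propene and delivers 13. The quaternary C1 and the ketal carbon C4 flank that alkene, so this closure is the demanding step of the detour.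

**Step 8.** Facial selectivity of the borane addition may be poor or reversed. The C1 methyl shields one face of C5=C6, but the folded seven-membered ring (C8 and C10) shields the other, so addition on the methyl face would give the cis ring fusion.

**Step 12.** The catalyst may meet a mismatched substrate: the neopentyl C10 arm is not much smaller than the alkenyl arm, and the ring may impose its own facial bias, so the 9S selectivity may erode.

Fallback, from 22 back to 23: the centre is corrected by inversion instead of being set by the catalyst. Luche reduction (NaBH4, CeCl3·7H2O, MeOH) under substrate control is expected to favour the (9R)-allylic alcohol F7, with hydride entering anti to the C1 methyl. Mitsunobu reaction with 4-nitrobenzoic acid, PPh3 and diisopropyl azodicarboxylate gives the inverted (9S)-4-nitrobenzoate F8, and methanolysis (K2CO3, MeOH) gives 23.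

**Step 13.** Hydrolysis of the hindered, β-oxygenated dioxolane may be slow. Forcing it may bring on ionisation of the allylic C9–O or C6–O bonds, loss of the silyl ether or elimination across C5–C6.

Fallback, from 23 back to 26: the order of events is changed so that no free allylic alcohol meets acid. 23 is acetylated first to the ketal acetate F9, and the ketal is then hydrolysed with the stronger p-toluenesulfonic acid in acetone/H2O to the keto acetate F10. The isopropyl group is added with the cerium reagent from iPrMgCl and CeCl3 at −78 °C, relying on the preference of organocerium reagents for ketones over esters. This gives 26 directly and bypasses 24 and 25.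

**Step 14.** The addition may be diverted by enolisation at C5 (with loss of the silyloxy group), by β-hydride reduction of the hindered ketone by the secondary alkyl reagent, or by attack on the wrong face. The last is a real possibility because the C6 silyloxy group lies on the face from which the reagent is meant to come, opposite the C1 methyl.

Fallback, from 24 back to 25: the group is introduced as an sp2 nucleophile that is smaller, cannot donate a β-hydride and is then saturated. Isopropenylmagnesium bromide with CeCl3 in THF at −78 °C gives the isopropenyl carbinol F11. Hydrogenation with RhCl(PPh3)3 and H2 in benzene reduces the 1,1-disubstituted alkene in preference to the trisubstituted ring alkene and gives 25.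

## Further compounds

F1 | step 6 | 1-(7-methyl-1,4-dioxaspiro[4.4]non-6-en-6-yl)ethan-1-one | CC(=O)C1=C(C)CCC12OCCO2
F2 | step 6 | (1R)-1-(7-methyl-1,4-dioxaspiro[4.4]non-6-en-6-yl)ethan-1-ol | C[C@@H](O)C1=C(C)CCC12OCCO2
F3 | step 6 | (1R)-1-(7-methyl-1,4-dioxaspiro[4.4]non-6-en-6-yl)ethyl acetate | C[C@@H](OC(C)=O)C1=C(C)CCC12OCCO2
F4 | step 6 | 2-[(6Z,7R)-6-ethylidene-7-methyl-1,4-dioxaspiro[4.4]nonan-7-yl]acetic acid | OC(=O)C[C@@]1(C)CCC2(OCCO2)/C1=C\C
F5 | step 6 | 2-[(6Z,7R)-6-ethylidene-7-methyl-1,4-dioxaspiro[4.4]nonan-7-yl]-N-methoxy-N-methylacetamide | CON(C)C(=O)C[C@@]1(C)CCC2(OCCO2)/C1=C\C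
F6 | step 6 | 1-[(6Z,7R)-6-ethylidene-7-methyl-1,4-dioxaspiro[4.4]nonan-7-yl]hex-5-en-2-one | C=CCCC(=O)C[C@@]1(C)CCC2(OCCO2)/C1=C\C
F7 | step 12 | (1R,5S,6S,9R)-allylic alcohol, C9 epimer of 23 | O[C@@H]1C[C@@]2(C)CCC3(OCCO3)[C@@H]2[C@@H](O[Si](C)(C)C(C)(C)C)C=C1C
F8 | step 12 | (1R,5S,6S,9S)-C9 4-nitrobenzoate of 23 | O=C(O[C@H]1C[C@@]2(C)CCC3(OCCO3)[C@@H]2[C@@H](O[Si](C)(C)C(C)(C)C)C=C1C)c1ccc(cc1)[N+](=O)[O-]
F9 | step 13 | (1R,5S,6S,9S)-C9 acetate of 23 (C4 ethylene ketal, C6 silyl ether) | CC(=O)O[C@H]1C[C@@]2(C)CCC3(OCCO3)[C@@H]2[C@@H](O[Si](C)(C)C(C)(C)C)C=C1C
F10 | step 13 | (1R,5S,6S,9S)-keto acetate (C4 ketone, C9 acetate, C6 silyl ether) | CC(=O)O[C@H]1C[C@@]2(C)CCC(=O)[C@@H]2[C@@H](O[Si](C)(C)C(C)(C)C)C=C1C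
F11 | step 14 | (1R,4S,5S,6S,9S)-C4 isopropenyl carbinol (isopropenyl in place of isopropyl in 25; same arrangement in space at all five centres, the C4 descriptor changing only because isopropenyl outranks C5) | O[C@H]1C[C@@]2(C)CC[C@@](O)(C(C)=C)[C@@H]2[C@@H](O[Si](C)(C)C(C)(C)C)C=C1C
A1 | alternative 1 | (S)-citronellol | OCC[C@@H](C)CCC=C(C)C
A2 | alternative 1 | methyl (6S)-8-[(tert-butyldimethylsilyl)oxy]-2-diazo-6-methyl-3-oxooctanoate | CC(C)(C)[Si](C)(C)OCC[C@@H](C)CCC(=O)C(=[N+]=[N-])C(=O)OC
A3 | alternative 1 | methyl 2-[2-[(tert-butyldimethylsilyl)oxy]ethyl]-2-methyl-5-oxocyclopentane-1-carboxylate (configuration as drawn) | CC(C)(C)[Si](C)(C)OCC[C@@]1(C)CCC(=O)[C@@H]1C(=O)OC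
A4 | alternative 2 | epoxy enol silane: C4–C5 epoxide with isopropyl on C4, triethylsilyl enol ether C6=C7, (E,E)-diene C8=C9–C10=C1 (C5 configuration immaterial, drawn arbitrarily) | C/C=C/C=C(\C)CC[C@]1(C(C)C)O[C@@H]1C(=C)O[Si](CC)(CC)CC
A5 | alternative 2 | bicyclic C6 ketone with C4 triethylsilyl ether, C8 methyl, C9=C10 alkene and quaternary C1 | C1=C[C@@]2(C)CC[C@@](O[Si](CC)(CC)CC)(C(C)C)[C@@H]2C(=O)C[C@H]1C
A6 | alternative 3 | (E)-2-(trimethylsilyl)ethenylmagnesium bromide | C[Si](C)(C)/C=C/[Mg]Br
A7 | alternative 3 | (Z)-3-iodobut-2-enal | O=C/C=C(/C)I
A8 | alternative 3 | trans-2,3-disubstituted cyclopentanone aldol with C1, C5 and C6 set | C[Si](C)(C)/C=C/[C@@]1(C)CCC(=O)[C@@H]1[C@@H](O)/C=C(/C)I
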